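## Analysis of the target

CNP0174755.1 is a cis-fused eremophilane: a decalin (ring A: C1–C5 and C10; ring B: C5–C10) with a quaternary, methyl-bearing C5, a methyl on C4, an isopropenyl group on C7, a ketone at C8 and (Z)-2-methylbut-2-enoate (angelate) esters on C3 and C9. With the C5 methyl defined as β, the six stereocentres are 3α-O, 4β-Me, 5β-Me, 7β-isopropenyl, 9β-O and 10β-H. In the chair–chair conformer that has C4 axial on ring B, the substituents on C3, C4, C7 and C9 are all equatorial and only the C5 methyl is axial (on ring A). C7 and C9 are α to the C8 ketone and C4 becomes epimerisable once C3 is a ketone, but C5, C10 and the C3 carbinol cannot be corrected by enolisation. The sensitive groups are the two angelates (they isomerise to tiglates under nucleophilic acyl-transfer catalysis), the α-acyloxy ketone, and the β,γ-unsaturated ketone, whose isopropenyl double bond moves into conjugation with C8 under prolonged acid or base. The difficulties are the quaternary C5 next to tertiary C4 inside a cis ring fusion, the C8/C9 oxygenation beside the labile C7, and an equatorial C3 oxygen that lies 1,3 to the axial C5 methyl. The plan rests on one feature: with C3 written as an enol ether, O=C8–C7–C6–C5–C4=C3(O) is a δ,ε-unsaturated ketone, the retron of an oxy-Cope rearrangement. Reconnecting C3 to C8 and cutting C5–C6 turns ring B and the C3–C4 edge into a 2-alkenylbicyclo[2.2.2]oct-5-en-2-ol in which C5 already carries its methyl, C8 and C9 their oxygens, and C10 is a bridgehead.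

## Retrosynthetic reasoning

**C9 ester.** The last bond made is the C9–O acyl bond of 27, which is cut to the α-hydroxy ketone 25 and angelic acid 23. It comes last because an acyloxy group beside the C8 ketone would not survive hydride, phosphine or strong base. Forward, 23 has to be transferred through the mixed anhydride 26 without a nucleophilic acylation catalyst so that the Z double bond is kept. 25 goes back to its 4-methoxybenzyl ether 24: C9 needs an ether that passes the strongly basic key step and comes off oxidatively beside an ester and two alkenes.

**C3 ester, with inversion.** The C3–O bond of 24 is cut with inversion, to the axial 3β-alcohol 22 and 23. The equatorial 3α-oxygen cannot be reached by direct reduction: C3 of the dione 21 lies 1,3 to the axial C5 methyl, so a hydride enters from the α face and gives the axial alcohol. Equilibrating or electron-transfer reductions that would give the equatorial alcohol would destroy the α-alkoxy ketone at C8/C9. The axial alcohol is therefore made on purpose, with a bulky hydride that also distinguishes C3 from the more substituted C8 carbonyl. The carboxylate of 23 then displaces the activated axial oxygen from the open α face, which sets C3 and installs the first ester in one operation.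

**C3 carbonyl and C4.** The C3 ketone of 21 is traced to the methyl enol ether 20 (C4–H bond cut). The enol ether is the regiodefined, masked form in which the key step delivers C3. Forward, the proton must enter C4 so that the methyl becomes equatorial (4β). This is the kinetically favoured path and also the stable arrangement, because a 4α-methyl would be syn-axial to C9.

**Key disconnection.** In 20 the bond C5–C6 is cut and C3–C8 is reconnected, which leads through the dienolate 19 and the alkoxide 18 to the bicyclic alcohol 17. This one operation removes ring B, the quaternary centre and the cis ring fusion, and leaves a rigid bicycle whose stereocentres are easy to set. Forward, the [3,3] shift has to form the bond to a fully substituted alkene carbon, and the enolate has to be protonated at C7 and not at the terminal CH2. C9 is deliberately brought in with its final configuration and is never equilibrated: with C5, C10 and C9 fixed, the equatorial positions at C7 and C4 are the target's, whereas a free equilibration of C4, C7 and C9 together could drift into the other all-equatorial series of the flipped decalin.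

**C9 ether, resolution and C9–H.** 17 is the 4-methoxybenzyl ether of the diol 16. 16 is obtained from racemic 14 through the camphanate 15, because the cycloaddition that creates the bicycle starts from an achiral dienone. A covalent diastereomer separation is chosen over an enzymatic acylation, since the carbinol is flanked by a quaternary carbon and a bridgehead. The C3–H bond of the diol 14 (the future C9) is cut to the α-hydroxy ketone 13, and 13 to the dimethyl ketal 12. Forward, the dienyl group on C2 shields one face of the C3 carbonyl, so hydride delivery gives the hydroxyl syn to the C5=C6 bridge, which is what becomes 9β.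

**C7–C8 bond and the ethano bridge.** 12 is traced to the sulfone 11 (C–S bond) and 11 to the ketone 6 plus the dienyl nucleophile 10, made via 9 from the hydrazone 8 of the enone 7. The sulfone is removed only after the ketone has been consumed, so that no α-alkoxy ketone is exposed to a dissolving metal. The ketone of 6 has no α-hydrogen, so addition is the only course open to the nucleophile, and it has to come from the face of the etheno bridge.

**Bicycle.** 6 is cut across C1–C7 and C4–C8 (C2–C3 and C1–C10 of the eremophilane) to the masked o-benzoquinone 5 and phenyl vinyl sulfone 4, which serves as an ethylene equivalent. 5 comes from oxidation of the phenol 3. This places the bridgehead methoxy group (future C3 oxygen), the ketone (C8), the ketal (C9) and both alkene methyls (C4, C5) in one step.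

**Phenol.** 3 is cut at the aryl–methyl bond to the bromide 2 and then to commercial 1, whose two free ring positions are equivalent.

## Alternatives that were turned down

**Alternative 1:** Ring A is disconnected at C4–C5 and C1–C10, giving the quinone A2 as ring B and the silyloxy diene A3. The forward key step is an enantioselective Diels–Alder reaction under a chiral oxazaborolidinium Lewis acid, in which the methyl-bearing double bond of A2 takes up A3 endo to give the cis-fused enedione A1.
- For: two simple partners, catalytic absolute control, and quaternary C5 with the cis fusion set in the opening step. On enantiocontrol it is better than the chosen route, which needs a resolution.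
- Against: ring B arrives as a 6,9-dione with a C7=C8 methoxy enone. C6 must be deoxygenated, the isopropenyl group brought to C7, and the C9 carbonyl reduced to the 9β-alcohol while C10, now α to a ketone, is free to epimerise. The C4 methyl arrives epimeric, and the C3 ketone poses the same axial/equatorial problem as here. The bond C4–C5 must also join two methyl-bearing carbons in the orientation set by the catalyst.
- Comparison: the chosen route gives up catalytic asymmetry, but it delivers C3, C8 and C9 at the right oxidation level and the C7 substituent in the same step that closes ring B, so the steps after the key step are few.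

**Alternative 2:** Both rings are disconnected at once back to the acyclic diphosphate A5. The forward key step is a terpene cyclase (aristolochene synthase, magnesium-dependent) that ionises A5, closes the ten-membered ring, closes the decalin transannularly, shifts hydride and methyl, and loses a proton to give (+)-aristolochene A4.
- For: all fifteen carbons, both rings and the C4/C5 methyl pair as a single enantiomer in one step; no chemical route matches this for the skeleton.
- Against: A4 carries no oxygen. C3 is an unactivated methylene that would need a site- and face-selective C–H oxidation. C8 and C9 must be oxidised from the Δ9 alkene, the ring fusion hydrogen must be added cis, and C7 arrives with the opposite configuration (correctable only once C8 is a ketone). Enzyme and substrate supply add work outside the flask.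
- Comparison: the chosen route is longer to the skeleton but places every oxygen by construction.

**Alternative 3:** Ring A is disconnected at C1–C10, back to the N-acyloxyphthalimide A7, in which a 4-methylcyclohexa-2,5-dienone carries the C1–C4 chain. The forward key step is cathodic reduction, which releases the primary C1 radical; it adds 6-exo to one enone arm, and the resulting enolate is protonated at C9 to give A6.
- For: the quaternary carbon exists before the cyclisation, the tether forces the cis fusion, conditions are mild, and absolute configuration comes from the chain without a resolution.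
- Against: which enone arm reacts is decided by the chain stereocentres, and A6 has C3 and C4 opposite to the target relative to C5/C10. C4 cannot be epimerised unless C3 is oxidised, which brings back the C3 reduction problem. C9 still lacks its oxygen, and C7 lacks the isopropenyl group, which must be attached at the α-carbon of an enone.
- Comparison: the chosen route sets C9 and C7 in or before the key step and needs no inversion of a methyl-bearing centre.

Key step: step 12

Remark on the chemistry: eremophilane numbering is used for all decalins and β is the face of the C5 methyl; bicyclic intermediates keep the locants of 17; racemic intermediates are drawn as the enantiomer that is carried on after step 9.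

Remark on the chemistry: in a bicyclo[2.2.2]octene the two bridgehead descriptors are coupled; 17 is written with the only consistent pair that has the dienyl group syn to the C5=C6 bridge and leads to 20.

## Route

Step 1
Reactants: 1 2,6-dimethoxy-4-methylphenol
Product: 2 3-bromo-2,6-dimethoxy-4-methylphenol
Conditions: NBS (1.0 equiv), MeCN, 0 °C to 25 °C
Reagents that add atoms: N-bromosuccinimide, O=C1CCC(=O)N1Br
Why: Electrophilic aromatic bromination; the two free positions are equivalent and each is activated by one ortho and one para methoxy group, so monobromination can give only this product.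

Step 2
Reactants: 2 3-bromo-2,6-dimethoxy-4-methylphenol
Product: 3 2,6-dimethoxy-3,4-dimethylphenol
Conditions: trimethylboroxine, Pd(OAc)2 (5 mol %), SPhos (10 mol %), K3PO4, toluene–H2O, 100 °C
Reagents that add atoms: trimethylboroxine, CB1OB(C)OB(C)O1
Why: Suzuki–Miyaura methylation; the electron-rich, doubly ortho-substituted bromide calls for a bulky electron-rich phosphine, and the free phenol is tolerated as its phenoxide.

Step 3
Reactants: 3 2,6-dimethoxy-3,4-dimethylphenol; 4 phenyl vinyl sulfone
Product: 6 racemic 1,3,3-trimethoxy-5,6-dimethyl-7-endo-(phenylsulfonyl)bicyclo[2.2.2]oct-5-en-2-one, via dienone ketal 5 (not isolated)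
Conditions: PhI(OAc)2 (1.1 equiv), NaHCO3, MeOH, 0 °C, 4 (3 equiv) present; then toluene, 110 °C
Reagents that add atoms: methanol, CO
Why: Oxidative dearomatisation with hypervalent iodine should give the masked o-benzoquinone 5 by methanol capture at C6, the ortho carbon not flanked by a methyl group. 5 then undergoes a Diels–Alder reaction across its diene termini with the electron-poor dienophile, the sulfonyl carbon bonding to the methoxy-bearing terminus (ortho rule) and endo. Regio- and stereochemistry at the sulfonyl carbon have no consequence because the sulfone is removed in step 6.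

Step 4
Reactants: 7 3-methylbut-3-en-2-one
Product: 8 (E)-3-methylbut-3-en-2-one 2,4,6-triisopropylbenzenesulfonylhydrazone
Conditions: 2,4,6-triisopropylbenzenesulfonyl hydrazide, HCl (cat.), MeOH, 0 °C to 25 °C
Reagents that add atoms: 2,4,6-triisopropylbenzenesulfonyl hydrazide, CC(C)c1cc(C(C)C)c(S(=O)(=O)NN)c(C(C)C)c1
Why: Acid-catalysed hydrazone condensation, faster than conjugate addition on this α-branched enone; the isomer with the sulfonamide syn to the methyl group is the one that can be deprotonated at that methyl group in the next step.

Step 5
Reactants: 8 (E)-3-methylbut-3-en-2-one 2,4,6-triisopropylbenzenesulfonylhydrazone; 6 racemic 1,3,3-trimethoxy-5,6-dimethyl-7-endo-(phenylsulfonyl)bicyclo[2.2.2]oct-5-en-2-one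
Product: 11 racemic 1,3,3-trimethoxy-5,6-dimethyl-2-(3-methylbuta-1,3-dien-2-yl)-7-endo-(phenylsulfonyl)bicyclo[2.2.2]oct-5-en-2-ol, via dienyllithium 9 (not isolated), via dienylcerium dichloride 10 (not isolated)
Conditions: 8 (2 equiv), n-BuLi (2.05 equiv per 8), THF, −78 °C to 0 °C; CeCl3, −78 °C; then 6, −78 °C to −40 °C; aq. NH4Cl
Reagents that add atoms: none
Why: Shapiro reaction (the hydrazone dianion loses sulfinate and N2) gives the 2-lithiodiene, and transmetallation to the organocerium makes it non-basic toward the sulfone C–H and strongly carbonyl-selective. Addition to the non-enolisable ketone should occur from the face of the etheno bridge, because the inward hydrogens of the ethano bridge shield the other face, so the dienyl group ends up syn to C5=C6 as the rearrangement requires.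

Step 6
Reactants: 11 racemic 1,3,3-trimethoxy-5,6-dimethyl-2-(3-methylbuta-1,3-dien-2-yl)-7-endo-(phenylsulfonyl)bicyclo[2.2.2]oct-5-en-2-ol
Product: 12 racemic 1,3,3-trimethoxy-5,6-dimethyl-2-(3-methylbuta-1,3-dien-2-yl)bicyclo[2.2.2]oct-5-en-2-ol
Conditions: 6% Na(Hg), Na2HPO4, MeOH–THF, −20 °C
Reagents that add atoms: none
Why: Reductive desulfonylation by electron transfer; it is placed after the ketone has been consumed so that no α-alkoxy ketone meets the amalgam, and a non-aryl 1,3-diene and a tetrasubstituted alkene are not reduced under these buffered conditions.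

Step 7
Reactants: 12 racemic 1,3,3-trimethoxy-5,6-dimethyl-2-(3-methylbuta-1,3-dien-2-yl)bicyclo[2.2.2]oct-5-en-2-ol
Product: 13 racemic 2-hydroxy-1-methoxy-5,6-dimethyl-2-(3-methylbuta-1,3-dien-2-yl)bicyclo[2.2.2]oct-5-en-3-one
Conditions: aq. HCl (2 M), THF, 25 °C
Reagents that add atoms: water, O
Why: Acetal hydrolysis through the C3 oxocarbenium ion; ionisation of the tertiary allylic alcohol is disfavoured by three flanking C–O bonds, the bridgehead ether cannot ionise, and the new ketone cannot enolise toward the bridgehead.

Step 8
Reactants: 13 racemic 2-hydroxy-1-methoxy-5,6-dimethyl-2-(3-methylbuta-1,3-dien-2-yl)bicyclo[2.2.2]oct-5-en-3-one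
Product: 14 racemic 1-methoxy-5,6-dimethyl-2-(3-methylbuta-1,3-dien-2-yl)bicyclo[2.2.2]oct-5-ene-2,3-diol (3-OH syn to C5=C6 and trans to 2-OH)
Conditions: NaBH4, MeOH, −20 °C
Reagents that add atoms: none
Why: Hydride reduction; the dienyl group on C2 is eclipsed with the etheno-side face of the C3 carbonyl, so hydride should enter from the ethano side and leave the new hydroxyl syn to C5=C6, the configuration that becomes 9β.

Step 9
Reactants: 14 racemic 1-methoxy-5,6-dimethyl-2-(3-methylbuta-1,3-dien-2-yl)bicyclo[2.2.2]oct-5-ene-2,3-diol
Product: 15 3-O-[(1S)-camphanoyl] ester of the enantiomer of 14 drawn in the compound list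
Conditions: (1S)-(−)-camphanic chloride, Et3N, DMAP (cat.), CH2Cl2, 0 °C to 25 °C; separation of the two diastereomers by chromatography or crystallisation
Reagents that add atoms: (1S)-(−)-camphanic chloride, O=C(Cl)[C@@]12CC[C@@](C)(C(=O)O1)C2(C)C
Why: Classical resolution through diastereomeric esters; only the secondary hydroxyl is acylated, and the crystalline camphanates allow the configuration to be assigned by X-ray analysis. An enzymatic acylation is not relied on because the carbinol is flanked by a quaternary carbon and a bridgehead.

Step 10
Reactants: 15 3-O-[(1S)-camphanoyl] ester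
Product: 16 enantiopure 1-methoxy-5,6-dimethyl-2-(3-methylbuta-1,3-dien-2-yl)bicyclo[2.2.2]oct-5-ene-2,3-diol
Conditions: K2CO3 (0.2 equiv), MeOH, 25 °C
Reagents that add atoms: none
Why: Base-catalysed transesterification of an activated ester; no stereocentre is touched.

Step 11
Reactants: 16 enantiopure diol
Product: 17 3-(4-methoxybenzyloxy)-1-methoxy-5,6-dimethyl-2-(3-methylbuta-1,3-dien-2-yl)bicyclo[2.2.2]oct-5-en-2-ol
Conditions: NaH (1.05 equiv), 4-methoxybenzyl chloride, n-Bu4NI (cat.), THF–DMF, 0 °C to 25 °C
Reagents that add atoms: 4-methoxybenzyl chloride, COc1ccc(CCl)cc1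
Why: Williamson etherification; the secondary alkoxide is alkylated while the tertiary hydroxyl between two fully substituted carbons stays free, and a sodium alkoxide of this type should not rearrange at this temperature.

Step 12
Reactants: 17 3-(4-methoxybenzyloxy)-1-methoxy-5,6-dimethyl-2-(3-methylbuta-1,3-dien-2-yl)bicyclo[2.2.2]oct-5-en-2-ol
Product: 20 3-methoxy-9β-(4-methoxybenzyloxy)-10βH-eremophila-3,11-dien-8-one (cis-fused; 5β-methyl; 7β-isopropenyl), via potassium alkoxide 18 (not isolated), via potassium dienolate 19 (not isolated)
Conditions: KH (3 equiv), 18-crown-6 (3 equiv), THF, 0 °C to 25 °C; then MeOH, −78 °C to −40 °C; then AcOH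
Reagents that add atoms: none
Why: Anionic oxy-Cope rearrangement, the known behaviour of 2-alkenylbicyclo[2.2.2]oct-5-en-2-ols, here with a 1,3-dien-2-yl group in place of vinyl: KH with 18-crown-6 gives the separated alkoxide 18, whose oxyanion weakens the adjacent C3–C8 bond, and the [3,3] shift forms C5–C6 between the dienyl CH2 and the alkene carbon that already bears the C5 methyl. Ring B is closed by this concerted shift through the boat-shaped transition state that the bicycle enforces, not by a separate cyclisation, while the bicycle opens into ring A with its C3=C4 methyl enol ether; the product is the extended enolate 19. C5 is new and is controlled by the bicycle: the dienyl group hangs from C8 on the side of the C5=C6 bridge that faces the C8–C9 bridge, so it can reach C5 from that face only and the C10 hydrogen must end up cis to the C5 methyl. C9 and C10 pass through unchanged. C7 is set on protonation: methanol protonates 19 at the α-carbon C7 and not at the terminal CH2 (the kinetic preference of dienolates), and because this proton transfer is reversible with the methoxide formed, C7 should settle as the equatorial 7β epimer dictated by the equatorial 9β ether. Acetic acid then stops the exchange before the double bond can move into conjugation. The step needs the dienyl group syn to the etheno bridge (step 5), an ether at C9 that cannot migrate to the neighbouring alkoxide as a silyl or acyl group would, and no other acidic C–H, all of which 17 provides.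

Step 13
Reactants: 20 3-methoxy-9β-(4-methoxybenzyloxy)-10βH-eremophila-3,11-dien-8-one
Product: 21 9β-(4-methoxybenzyloxy)-10βH-eremophil-11-ene-3,8-dione (4β-methyl)
Conditions: aq. HCl (0.5 M), THF, 0 °C to 25 °C, short reaction time
Reagents that add atoms: water, O
Why: Enol ether hydrolysis (C-protonation at C4, hydration, loss of methanol); the proton should enter the face that lets the C4 methyl swing away from C9, which is axial on ring A, giving the equatorial 4β-methyl that is also the stable epimer. Acid is kept dilute and brief so that the C8 ketone does not enolise toward the isopropenyl group.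

Step 14
Reactants: 21 9β-(4-methoxybenzyloxy)-10βH-eremophil-11-ene-3,8-dione
Product: 22 3β-hydroxy-9β-(4-methoxybenzyloxy)-10βH-eremophil-11-en-8-one
Conditions: LiBH(s-Bu)3 (1.05 equiv), THF, −78 °C; then H2O
Reagents that add atoms: none
Why: Bulky trialkylborohydride reduction of the less substituted ketone; the axial C5 methyl blocks the axial path to C3 (as in 3,3,5-trimethylcyclohexanone-type ketones), so hydride should enter from the α face and give the axial 3β-alcohol, which is made deliberately. The C8 carbonyl, with two branched α-carbons, should react more slowly.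

Step 15
Reactants: 22 3β-hydroxy-9β-(4-methoxybenzyloxy)-10βH-eremophil-11-en-8-one; 23 angelic acid
Product: 24 3α-angeloyloxy-9β-(4-methoxybenzyloxy)-10βH-eremophil-11-en-8-one
Conditions: PPh3, DIAD, toluene, 0 °C to 25 °C
Reagents that add atoms: none
Why: Mitsunobu esterification with inversion; the axial oxyphosphonium group is displaced by the carboxylate from the open α face, giving the equatorial 3α-ester with relief of the syn-axial O/CH3 strain. Angelic acid acts only as a carboxylate nucleophile and is never an activated acyl species, so its Z geometry should be retained.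

Step 16
Reactants: 24 3α-angeloyloxy-9β-(4-methoxybenzyloxy)-10βH-eremophil-11-en-8-one
Product: 25 3α-angeloyloxy-9β-hydroxy-10βH-eremophil-11-en-8-one
Conditions: DDQ (1.3 equiv), CH2Cl2–pH 7 buffer, 0 °C to 25 °C
Reagents that add atoms: none
Why: Oxidative cleavage of the 4-methoxybenzyl ether (benzylic hydride abstraction, then hydrolysis of the oxocarbenium ion); the neutral buffered medium spares the angelate, the isopropenyl group and the epimerisable C7 and C9.

Step 17
Reactants: 25 3α-angeloyloxy-9β-hydroxy-10βH-eremophil-11-en-8-one; 23 angelic acid
Product: 27 3α,9β-bis(angeloyloxy)-10βH-eremophil-11-en-8-one (CNP0174755.1), via mixed anhydride 26 (not isolated)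
Conditions: 23, 2,4,6-trichlorobenzoyl chloride, Et3N, toluene, 25 °C; then 25, 80 °C
Reagents that add atoms: none
Why: Yamaguchi esterification run without DMAP; the alcohol attacks the less hindered angeloyl carbonyl of the mixed anhydride, and leaving out a nucleophilic amine catalyst avoids Z to E isomerisation to the tiglate. Triethylamine in toluene is too weak a base to enolise the C8 ketone appreciably.

## Compound list

1 | 2,6-dimethoxy-4-methylphenol | COc1cc(C)cc(OC)c1O | starting material
2 | 3-bromo-2,6-dimethoxy-4-methylphenol | COc1cc(C)c(Br)c(OC)c1O | intermediate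
3 | 2,6-dimethoxy-3,4-dimethylphenol | COc1cc(C)c(C)c(OC)c1O | intermediate
4 | phenyl vinyl sulfone | C=CS(=O)(=O)c1ccccc1 | starting material
5 | 2,6,6-trimethoxy-3,4-dimethylcyclohexa-2,4-dien-1-one (not isolated) | COC1=C(C)C(C)=CC(OC)(OC)C1=O | intermediate
6 | racemic 1,3,3-trimethoxy-5,6-dimethyl-7-endo-(phenylsulfonyl)bicyclo[2.2.2]oct-5-en-2-one (sulfonyl syn to C5=C6) | O=C1C(OC)(OC)[C@H]2C[C@H](S(=O)(=O)c3ccccc3)[C@]1(OC)C(C)=C2C | intermediate
7 | 3-methylbut-3-en-2-one | CC(=O)C(C)=C | starting material
8 | (E)-3-methylbut-3-en-2-one 2,4,6-triisopropylbenzenesulfonylhydrazone | C=C(C)/C(C)=N/NS(=O)(=O)c1c(C(C)C)cc(C(C)C)cc1C(C)C | intermediate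
9 | (3-methylbuta-1,3-dien-2-yl)lithium (not isolated) | [Li]C(=C)C(C)=C | intermediate
10 | (3-methylbuta-1,3-dien-2-yl)cerium dichloride (not isolated) | Cl[Ce](Cl)C(=C)C(C)=C | intermediate
11 | racemic 1,3,3-trimethoxy-5,6-dimethyl-2-(3-methylbuta-1,3-dien-2-yl)-7-endo-(phenylsulfonyl)bicyclo[2.2.2]oct-5-en-2-ol (dienyl syn to C5=C6) | C=C(C)C(=C)[C@]1(O)C(OC)(OC)[C@H]2C[C@H](S(=O)(=O)c3ccccc3)[C@]1(OC)C(C)=C2C | intermediate
12 | racemic 1,3,3-trimethoxy-5,6-dimethyl-2-(3-methylbuta-1,3-dien-2-yl)bicyclo[2.2.2]oct-5-en-2-ol | C=C(C)C(=C)[C@]1(O)C(OC)(OC)[C@H]2CC[C@]1(OC)C(C)=C2C | intermediate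
13 | racemic 2-hydroxy-1-methoxy-5,6-dimethyl-2-(3-methylbuta-1,3-dien-2-yl)bicyclo[2.2.2]oct-5-en-3-one | C=C(C)C(=C)[C@]1(O)C(=O)[C@H]2CC[C@]1(OC)C(C)=C2C | intermediate
14 | racemic 1-methoxy-5,6-dimethyl-2-(3-methylbuta-1,3-dien-2-yl)bicyclo[2.2.2]oct-5-ene-2,3-diol (3-OH syn to C5=C6) | C=C(C)C(=C)[C@]1(O)[C@H](O)[C@H]2CC[C@]1(OC)C(C)=C2C | intermediate
15 | 3-O-[(1S)-camphanoyl] ester of the drawn enantiomer of 14 | C=C(C)C(=C)[C@]1(O)[C@H](OC(=O)[C@@]45CC[C@@](C)(C(=O)O4)C5(C)C)[C@H]2CC[C@]1(OC)C(C)=C2C | intermediate
16 | enantiopure 1-methoxy-5,6-dimethyl-2-(3-methylbuta-1,3-dien-2-yl)bicyclo[2.2.2]oct-5-ene-2,3-diol | C=C(C)C(=C)[C@]1(O)[C@H](O)[C@H]2CC[C@]1(OC)C(C)=C2C | intermediate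
17 | 3-(4-methoxybenzyloxy)-1-methoxy-5,6-dimethyl-2-(3-methylbuta-1,3-dien-2-yl)bicyclo[2.2.2]oct-5-en-2-ol (dienyl and ether oxygen both syn to C5=C6) | C=C(C)C(=C)[C@]1(O)[C@H](OCc2ccc(OC)cc2)[C@H]3CC[C@]1(OC)C(C)=C3C | intermediate
18 | potassium alkoxide of 17 (not isolated) | C=C(C)C(=C)[C@]1([O-])[C@H](OCc2ccc(OC)cc2)[C@H]3CC[C@]1(OC)C(C)=C3C.[K+] | intermediate
19 | potassium 3-methoxy-9β-(4-methoxybenzyloxy)-10βH-eremophila-3,7,11-trien-8-olate (not isolated) | C=C(C)C=1C[C@@]2(C)[C@H](CCC(OC)=C2C)[C@@H](OCc3ccc(OC)cc3)C=1[O-].[K+] | intermediate
20 | 3-methoxy-9β-(4-methoxybenzyloxy)-10βH-eremophila-3,11-dien-8-one (5β-methyl, 7β-isopropenyl) | C=C(C)[C@H]1C[C@@]2(C)[C@H](CCC(OC)=C2C)[C@@H](OCc3ccc(OC)cc3)C1=O | intermediate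
21 | 9β-(4-methoxybenzyloxy)-10βH-eremophil-11-ene-3,8-dione (4β,5β-dimethyl, 7β-isopropenyl) | C=C(C)[C@H]1C[C@@]2(C)[C@H](CCC(=O)[C@@H]2C)[C@@H](OCc3ccc(OC)cc3)C1=O | intermediate
22 | 3β-hydroxy-9β-(4-methoxybenzyloxy)-10βH-eremophil-11-en-8-one | C=C(C)[C@H]1C[C@@]2(C)[C@H](CC[C@H](O)[C@@H]2C)[C@@H](OCc3ccc(OC)cc3)C1=O | intermediate
23 | angelic acid, (Z)-2-methylbut-2-enoic acid | C/C=C(/C)C(=O)O | starting material
24 | 3α-angeloyloxy-9β-(4-methoxybenzyloxy)-10βH-eremophil-11-en-8-one | C=C(C)[C@H]1C[C@@]2(C)[C@H](CC[C@@H](OC(=O)/C(C)=C\C)[C@@H]2C)[C@@H](OCc3ccc(OC)cc3)C1=O | intermediate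
25 | 3α-angeloyloxy-9β-hydroxy-10βH-eremophil-11-en-8-one | C=C(C)[C@H]1C[C@@]2(C)[C@H](CC[C@@H](OC(=O)/C(C)=C\C)[C@@H]2C)[C@@H](O)C1=O | intermediate
26 | angelic 2,4,6-trichlorobenzoic anhydride (not isolated) | C/C=C(/C)C(=O)OC(=O)c1c(Cl)cc(Cl)cc1Cl | intermediate
27 | CNP0174755.1, 3α,9β-bis(angeloyloxy)-10βH-eremophil-11-en-8-one (4β,5β-dimethyl, 7β-isopropenyl) | C=C(C)[C@H]1C[C@@]2(C)[C@H](CC[C@@H](OC(=O)/C(C)=C\C)[C@@H]2C)[C@@H](OC(=O)/C(C)=C\C)C1=O | target

## Step count and least certain steps

Total: 17 steps. Longest linear sequence: 16 steps (steps 1–3 and 5–17, from 1); step 4 is a one-step branch.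

**Step 12 (key step).** The alkoxide may cleave the C3–C8 bond without the dienyl terminus bonding to C5, because the receiving alkene carbon is fully substituted; this fragmentation without recombination would give ring-opened material. A second failure mode is loss of the C7 configuration or migration of the isopropenyl double bond into conjugation during the methoxide-mediated protonation. Fallback: starting from 17, the tertiary hydroxyl is silylated (N-trimethylsilylimidazole, CH2Cl2) to the trimethylsilyl ether F1. F1 is heated neutral in degassed o-dichlorobenzene (sealed tube, about 200 °C), so the same [3,3] shift proceeds without a free alkoxide and gives the silyl dienol ether F2. Buffered fluoride (Bu4NF, AcOH, THF, −40 °C) then releases the ketone, and the route is rejoined at 20.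

**Step 3.** The nucleophile may be captured at the wrong ortho carbon (both carry methoxy and differ only in the neighbouring methyl), and a slow cycloaddition would let the dienone dimerise. Fallback: starting from 2, the bromophenol itself is oxidised (PhI(OAc)2, MeOH). The bromine next to C2 disfavours cation character there and steers methanol to C6, giving the bromo dienone ketal F3, which is trapped by 4 to give the vinyl bromide adduct F4. Suzuki methylation of F4 (trimethylboroxine, Pd(OAc)2, SPhos, K3PO4) then leads back to 6.

**Step 5.** The branched dienyl nucleophile may fail to add to a carbonyl flanked by two fully substituted carbons, or be consumed by proton transfer from the sulfone. Fallback: starting from 6, the slim 1-propynylmagnesium bromide is added (THF, 0 °C) to give the propynyl carbinol F5. Ethylene–alkyne cross metathesis (second-generation Grubbs catalyst, ethylene at 1 atm, toluene, 60 °C) then converts the internal alkyne into the 2,3-disubstituted diene, rejoining at 11.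

**Step 14.** The hydride may also reduce the C8 carbonyl, which is activated by the α-alkoxy group (over-reduction, loss of chemoselectivity). Fallback: starting from 21, a ketoreductase is selected from a panel (NADPH with glucose/glucose dehydrogenase recycling, phosphate buffer–DMSO, 30 °C) to reduce only the unhindered C3 ketone, from the β face, to the equatorial 3α-alcohol F6. F6 is acylated with 23 through 26 (conditions of step 17), which rejoins the route at 24 and bypasses 22 and the inversion.

**Step 15.** Elimination may compete with substitution (the axial oxyphosphonium group has two antiperiplanar axial hydrogens), or acyl transfer may occur with retention on a hindered alcohol. Fallback: starting from 22, the alcohol is converted (chloromethanesulfonyl chloride, pyridine, 0 °C) into the chloromethanesulfonate F7. F7 is displaced with the cesium salt of 23 (from 23 and Cs2CO3; 18-crown-6, toluene, 60 °C), an SN2 reaction of a carboxylate salt in which no activated angeloyl species occurs, rejoining at 24.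

## Further compounds

F1 | step 12 | 3-(4-methoxybenzyloxy)-1-methoxy-5,6-dimethyl-2-(3-methylbuta-1,3-dien-2-yl)-2-(trimethylsilyloxy)bicyclo[2.2.2]oct-5-ene | C=C(C)C(=C)[C@]1(O[Si](C)(C)C)[C@H](OCc2ccc(OC)cc2)[C@H]3CC[C@]1(OC)C(C)=C3C
F2 | step 12 | 3-methoxy-9β-(4-methoxybenzyloxy)-8-(trimethylsilyloxy)-10βH-eremophila-3,7,11-triene | C=C(C)C=1C[C@@]2(C)[C@H](CCC(OC)=C2C)[C@@H](OCc3ccc(OC)cc3)C=1O[Si](C)(C)C
F3 | step 3 | 3-bromo-2,6,6-trimethoxy-4-methylcyclohexa-2,4-dien-1-one | COC1=C(Br)C(C)=CC(OC)(OC)C1=O
F4 | step 3 | racemic 6-bromo-1,3,3-trimethoxy-5-methyl-7-endo-(phenylsulfonyl)bicyclo[2.2.2]oct-5-en-2-one | O=C1C(OC)(OC)[C@H]2C[C@H](S(=O)(=O)c3ccccc3)[C@]1(OC)C(Br)=C2C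
F5 | step 5 | racemic 1,3,3-trimethoxy-5,6-dimethyl-7-endo-(phenylsulfonyl)-2-(prop-1-yn-1-yl)bicyclo[2.2.2]oct-5-en-2-ol (propynyl syn to C5=C6) | CC#C[C@]1(O)C(OC)(OC)[C@H]2C[C@H](S(=O)(=O)c3ccccc3)[C@]1(OC)C(C)=C2C
F6 | step 14 | 3α-hydroxy-9β-(4-methoxybenzyloxy)-10βH-eremophil-11-en-8-one | C=C(C)[C@H]1C[C@@]2(C)[C@H](CC[C@@H](O)[C@@H]2C)[C@@H](OCc3ccc(OC)cc3)C1=O
F7 | step 15 | 3β-(chloromethanesulfonyloxy)-9β-(4-methoxybenzyloxy)-10βH-eremophil-11-en-8-one | C=C(C)[C@H]1C[C@@]2(C)[C@H](CC[C@H](OS(=O)(=O)CCl)[C@@H]2C)[C@@H](OCc3ccc(OC)cc3)C1=O
A1 | alternative 1 | cis-fused endo quinone adduct (6,9-dione, 8-methoxy-7-ene, 3-silyl enol ether) | O=C1C=C(OC)C(=O)[C@H]2CC=C(O[Si](C)(C)C(C)(C)C)[C@@H](C)[C@@]12C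
A2 | alternative 1 | 2-methoxy-5-methyl-1,4-benzoquinone | COC1=CC(=O)C(C)=CC1=O
A3 | alternative 1 | (Z)-tert-butyldimethyl(penta-1,3-dien-3-yloxy)silane | C=C/C(O[Si](C)(C)C(C)(C)C)=C/C
A4 | alternative 2 | (+)-aristolochene | C=C(C)[C@@H]1C[C@@]2(C)C(CCC[C@@H]2C)=CC1
A5 | alternative 2 | (2E,6E)-farnesyl diphosphate | CC(C)=CCC/C(C)=C/CC/C(C)=C/COP(=O)(O)OP(=O)(O)O
A6 | alternative 3 | cis-fused 3-(tert-butyldimethylsilyloxy)eremophil-6-en-8-one core | C1=C[C@@]2(C)[C@H](CC[C@H](O[Si](C)(C)C(C)(C)C)[C@H]2C)CC1=O
A7 | alternative 3 | N-acyloxyphthalimide of 4-(tert-butyldimethylsilyloxy)-5-(1-methyl-4-oxocyclohexa-2,5-dien-1-yl)hexanoic acid | O=C(ON1C(=O)c2ccccc2C1=O)CC[C@H](O[Si](C)(C)C(C)(C)C)[C@@H](C)C1(C)C=CC(=O)C=C1
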